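The runs come from a simulation for an exercise, noise included.

The constants of this catalyst cycle are hidden, so two chemists argue from the curves, and both start from catalyst-minutes, loading times time, the normalised time axis of kinetic analysis: the west run at 4.00 min and the south-west run at 3.00 min stand at equal catalyst-minutes and read 34.4 % and 34.5 %.

| setting | west | south-west | north | Tuesday's | Thursday's | Monday's |
|---|---|---|---|---|---|---|
| starting material | 0.15 M | 0.15 M | 0.15 M | 0.15 M | 0.15 M (fed, over 4.0 min) | 0.15 M |
| partner | 0.30 M | 0.30 M | 0.30 M | 0.300 M | 0.300 M | 0.300 M (fed, over 4.0 min) |
| free catalyst | 7.5 mM | 10 mM | 16 mM | 7.5 mM | 7.5 mM | 7.5 mM |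
| remark | run made earlier | run made earlier | run made earlier | everything together at the start | all else is in the flask from the start; the feed brings no volume worth counting | all else is in the flask from the start; the feed brings no volume worth counting |
| time |  |  |  | 10 min | 10 min | 10 min |

| run | time / min | target / % |
|---|---|---|
| west | 0.333 | 1.5 |
| west | 1.00 | 8.8 |
| west | 1.50 | 12.4 |
| west | 2.50 | 21.7 |
| west | 4.00 | 34.4 |
| west | 5.00 | 42.7 |
| west | 6.00 | 51.7 |
| south-west | 1.33 | 14.6 |
| south-west | 3.00 | 34.5 |
| south-west | 4.00 | 44.5 |
| south-west | 6.00 | 65.4 |
| south-west | 8.00 | 79.9 |
| south-west | 10.0 | 92.0 |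
| north | 0.833 | 14.3 |
| north | 1.33 | 24.5 |
| north | 2.00 | 36.0 |
| north | 3.00 | 52.5 |
| north | 4.00 | 66.8 |
| north | 6.00 | 89.4 |
| north | 10.0 | 98.6 |

(each reading ± 1 percentage point)

* the flask with the highest amount of target, in percent of the starting material charged ("all alike" if they lie within 1.5 percentage points) (Tuesday's / Thursday's / Monday's / all alike)
* final target, as a percentage of the starting material charged, in Tuesday's
* final target, as a percentage of the starting material charged, in Thursday's
* final target, as a percentage of the starting material charged, in Monday's

- steps thought possible: starting material + catalyst intermediate B <-> catalyst intermediate C; catalyst intermediate A -> catalyst intermediate B; catalyst intermediate D -> free catalyst + target; partner + free catalyst <-> catalyst intermediate A; partner -> decomposition product; catalyst intermediate C -> catalyst intermediate D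

Tuesday's catalyst-minutes lie above those of the north reading at 4.00 min and below those of the south-west reading at 8.00 min, so between these readings both chemists take 75.8 % for Tuesday's, and there they also read a minute's worth, the share of the charge that one late minute at Tuesday's loading turns into target, of 0.0614 min⁻¹.

The first chemist holds that the clock is catalyst and nothing else, so a feed costs no minutes and the flasks read alike near that figure. The second answers that the earlier runs share one partner charge, 0.30 M, so the clock's dependence on partner is unread; if the rate followed a fed reagent in proportion, the clock ran on average at half speed during the feed, the lag was 2.00 min, and the fed flask read 63.5 %, so a fed flask belongs between these figures. The forecast takes this side, with Tuesday's first at 75.5 %, Thursday's at 70 % and Monday's at 68 %, the last “with an early lag”.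

Tuesday's gives 77.8 %, Thursday's 74.4 % and Monday's 67.7 %, so Tuesday's leads by more than the margin of 1.5 percentage points; the second chemist's view stands, and the clock view keeps flasks charged whole at the start, where it was drawn. Over the first 4.0 min, mean partner in Monday's was 0.136 M, half of Tuesday's 0.270 M. At the minute's worth, Monday's gap to Tuesday's reckons as a lag of 1.63 min, less than 2.00 min.

    starting material + catalyst intermediate B ⇌ catalyst intermediate C (K = 21.0 L mol⁻¹, k = 2.87 L mol⁻¹ s⁻¹)
    catalyst intermediate A → catalyst intermediate B (k = 0.0962 s⁻¹)
    catalyst intermediate D → free catalyst + target (k = 0.339 s⁻¹)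
    partner + free catalyst ⇌ catalyst intermediate A (K = 2.22 L mol⁻¹, k = 67.7 L mol⁻¹ s⁻¹)
    partner → decomposition product (k = 2.50 × 10⁻⁶ s⁻¹)
    catalyst intermediate C → catalyst intermediate D (k = 23.4 s⁻¹)

Monday's flask read at 6.0 min is the second case: that lag places it on the west curve at 4.37 min, between the readings at 4.00 min and 5.00 min, which gives 37.4 %, and the computed result is 38.1 %.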